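The target is read as the mono-cyclised, mono-reduced form of a twofold-symmetric diketo-diol, so the route rests on one small chiral lactone that carries carbinol C1' and ring carbon C4 of the oxolane (O1, C2–C5). The key step exploits the fact that C4 is configurationally labile as long as C1' is an aryl ketone and C5 an ester: a ketoreductase reduces racemic dimethyl 2-(4-benzyloxybenzoyl)succinate under dynamic kinetic resolution and the new hydroxyl closes a γ-lactone, which fixes both centres in one operation. A second aldol then gives a twofold-symmetric dilactone; two arylmagnesium additions from one stock solution, an ionic hydrogenation between them, and hydrogenolysis complete the synthesis.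

Key step: step 3

Remark: all phenols are carried as benzyl ethers (an ortho-silyloxy aryl anion could suffer a retro-Brook silyl shift, and aryl silyl ethers are at risk from the methoxide of step 1); the aryl nucleophile is used as its Grignard reagent, which is less basic toward the enolisable lactones and keeps as a stock solution; C1' and C2–C5 are the atom labels of the target's oxolane; 15, 17 and 18 can equilibrate between hydroxy ketone and cyclic hemiketal forms and are drawn in the form named.

Step 1
Reactants: 1 1-[4-(benzyloxy)phenyl]ethan-1-one; 2 dimethyl carbonate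
Product: 3 methyl 3-[4-(benzyloxy)phenyl]-3-oxopropanoate
Conditions: NaH, THF, reflux; aq. HCl
Reagents that add atoms: none
Why: Crossed Claisen condensation in which the sodium enolate of the aryl methyl ketone is C-acylated by dimethyl carbonate and the product is drained as its stabilised enolate, the benzyl ether being inert to NaH and methoxide.

Step 2
Reactants: 3 methyl 3-[4-(benzyloxy)phenyl]-3-oxopropanoate; 4 methyl bromoacetate
Product: 5 dimethyl 2-[4-(benzyloxy)benzoyl]butanedioate (racemic)
Conditions: K2CO3, acetone, rt
Reagents that add atoms: none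
Why: SN2 C-alkylation of the β-keto ester enolate by the reactive α-bromo ester, which should stop at mono-alkylation because the product is more hindered and less acidic; the new centre is deliberately left racemic.

Step 3
Reactants: 5 dimethyl 2-[4-(benzyloxy)benzoyl]butanedioate (racemic)
Product: 7 methyl (2R,3R)-2-[4-(benzyloxy)phenyl]-5-oxooxolane-3-carboxylate (trans), via hydroxy diester 6 (not isolated)
Conditions: ketoreductase (panel enzyme selected for the (R)-carbinol), NADP+ (cat.), D-glucose, glucose dehydrogenase, phosphate buffer pH 7/DMSO, 30 °C; extraction; PPTS (cat.), toluene, 60 °C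
Reagents that add atoms: none
Why: Enzyme-bound NADPH delivers hydride to one face of the aryl ketone of the α-epimer that fits the active site, while the other epimer of 5 racemises through its enol at pH 7 faster than it is reduced, so the racemate should funnel into hydroxy diester 6 (enzymatic dynamic kinetic resolution); the closest known reaction type is the ketoreductase or yeast reduction of α-substituted β-keto esters, 2-acylsuccinates included, to paraconic lactones. The lactone ring then closes in the 5-exo-trig mode by attack of the new hydroxyl on the CH2CO2Me carbonyl with loss of methanol, the only γ-lactone open to it because the other ester could give only a β-lactone. The C1' configuration (R) is controlled by the hydride face chosen by the enzyme, and panels offer both senses. C4 (R) is controlled by the enzyme's epimer preference and is backed by thermodynamics, since it remains α to an ester in 7 and any cis lactone can be converged on the trans isomer with a catalytic amine base such as DBU. The only selectivity the step itself must supply is therefore the carbinol face; the substrate secures the rest through its acidic α-hydrogen between two carbonyl groups and a neutral benzyl ether that leaves the ketone electronically like a 4-alkoxyacetophenone.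

Step 4
Reactants: 7 methyl (2R,3R)-2-[4-(benzyloxy)phenyl]-5-oxooxolane-3-carboxylate; 8 4-(benzyloxy)benzaldehyde
Product: 9 methyl (2R,3R,4S)-2-[4-(benzyloxy)phenyl]-4-{(R)-[4-(benzyloxy)phenyl](hydroxy)methyl}-5-oxooxolane-3-carboxylate (3,4-trans; anti aldol)
Conditions: LiN(iPr)2 (LDA), THF, −78 °C; 8, −78 °C; AcOH, −78 °C
Reagents that add atoms: none
Why: Aldol addition of the lithium lactone enolate, formed by kinetic deprotonation of the more acidic lactone CH2, in which the aldehyde should enter C3 anti to the C4 ester and the ring-locked E(O)-enolate should favour the anti adduct through a Zimmerman–Traxler chair, which is the (R)-carbinol needed at C2; the minor carbinol epimer is removed by chromatography.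

Step 5
Reactants: 9 methyl (2R,3R,4S)-2-[4-(benzyloxy)phenyl]-4-{(R)-[4-(benzyloxy)phenyl](hydroxy)methyl}-5-oxooxolane-3-carboxylate
Product: 11 (1R,2R,5R,6R)-2,6-bis[4-(benzyloxy)phenyl]-3,7-dioxabicyclo[3.3.0]octane-4,8-dione (cis-fused dilactone; both aryl groups exo), via cis hydroxy ester 10 (not isolated)
Conditions: LiN(iPr)2 (2.3 equiv), THF, −78 to −40 °C; AcOH, −78 °C; then PPTS (cat.), toluene, 50 °C
Reagents that add atoms: none
Why: Fráter–Seebach-type dianion formation followed by kinetic protonation, in which the chelated alkoxide–enolate cannot undergo retro-aldol cleavage and the proton should reach C3 from the face opposite both the C4 ester and the aryl group on the chelate ring, inverting C3 to the cis epimer 10 whose hydroxyl then lactonises 5-exo-trig onto the neighbouring ester; unchanged 9 cannot lactonise and is recycled.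

Step 6
Reactants: 12 4-bromobenzene-1,3-diol
Product: 13 2,4-bis(benzyloxy)-1-bromobenzene
Conditions: BnBr, K2CO3, DMF, 60 °C
Reagents that add atoms: benzyl bromide, BrCc1ccccc1
Why: Williamson ether synthesis on both phenoxides with a primary benzylic bromide.

Step 7
Reactants: 13 2,4-bis(benzyloxy)-1-bromobenzene
Product: 14 [2,4-bis(benzyloxy)phenyl]magnesium bromide (kept under argon as a titrated THF solution)
Conditions: Mg turnings (I2 crystal), THF, 40 °C; titration
Reagents that add atoms: magnesium, [Mg]
Why: Grignard reagent formation by insertion of magnesium into the aryl C–Br bond, to which the benzyl ethers are inert; the ortho-alkoxy group stabilises the reagent by chelation, so a single batch can be stored and should serve both step 8 and step 10.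

Step 8
Reactants: 11 (1R,2R,5R,6R)-2,6-bis[4-(benzyloxy)phenyl]-3,7-dioxabicyclo[3.3.0]octane-4,8-dione; 14 [2,4-bis(benzyloxy)phenyl]magnesium bromide
Product: 15 (1R,2R,5R,6R)-8-[2,4-bis(benzyloxy)phenyl]-2,6-bis[4-(benzyloxy)phenyl]-8-hydroxy-3,7-dioxabicyclo[3.3.0]octan-4-one (lactol; both C8 anomers)
Conditions: 14 (0.9 equiv) added slowly to 11, THF, −40 to 0 °C; AcOH, −40 °C
Reagents that add atoms: none
Why: Grignard 1,2-addition to a γ-lactone, which should stop at the cyclic magnesium hemiketalate; the two carbonyl groups of 11 are homotopic, so either gives the same lactol, a second addition is held back by the deficit of reagent and by the bulky anionic hemiketalate beside the remaining carbonyl, and the weakly basic arylmagnesium should not enolise the dilactone toward β-elimination of a carboxylate.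

Step 9
Reactants: 15 (1R,2R,5R,6R)-8-[2,4-bis(benzyloxy)phenyl]-2,6-bis[4-(benzyloxy)phenyl]-8-hydroxy-3,7-dioxabicyclo[3.3.0]octan-4-one
Product: 16 (1S,2R,5R,6R,8R)-8-[2,4-bis(benzyloxy)phenyl]-2,6-bis[4-(benzyloxy)phenyl]-3,7-dioxabicyclo[3.3.0]octan-4-one (C8 aryl endo)
Conditions: Et3SiH, BF3·OEt2, CH2Cl2, −78 °C; Et3N then aq. NaHCO3, −78 °C
Reagents that add atoms: none
Why: Ionic hydrogenation of the aryl hemiketal, in which BF3·OEt2 generates the aryl-stabilised oxocarbenium ion and Et3SiH should deliver hydride to its convex face, anti to the fused lactone at C3/C4, so that the new aryl group at C5 ends cis to the C4 substituent (R); the C1' oxygen is still acylated within the lactone and so is shielded from ionisation, the cis ring fusion forbids epimerisation at C4, and the cold quench avoids acid-mediated equilibration of the kinetic product.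

Step 10
Reactants: 16 (1S,2R,5R,6R,8R)-8-[2,4-bis(benzyloxy)phenyl]-2,6-bis[4-(benzyloxy)phenyl]-3,7-dioxabicyclo[3.3.0]octan-4-one; 14 [2,4-bis(benzyloxy)phenyl]magnesium bromide
Product: 17 [(2R,3R,4R,5R)-5-[2,4-bis(benzyloxy)phenyl]-2-[4-(benzyloxy)phenyl]-4-{(R)-[4-(benzyloxy)phenyl](hydroxy)methyl}oxolan-3-yl][2,4-bis(benzyloxy)phenyl]methanone
Conditions: 14 (1.5 equiv), THF, −40 to 0 °C; AcOH, −40 °C
Reagents that add atoms: none
Why: Grignard 1,2-addition to the remaining lactone from its open convex face, whose adduct gives the aryl ketone with release of the C1' hydroxyl; the ketone is α-branched and deactivated by two alkoxy donors and should resist a second addition of the bulky ortho-substituted reagent, while the weakly basic reagent and the cold acidic quench should leave C3, now α to a ketone, unepimerised.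

Step 11
Reactants: 17 [(2R,3R,4R,5R)-5-[2,4-bis(benzyloxy)phenyl]-2-[4-(benzyloxy)phenyl]-4-{(R)-[4-(benzyloxy)phenyl](hydroxy)methyl}oxolan-3-yl][2,4-bis(benzyloxy)phenyl]methanone
Product: 18 [(2R,3R,4R,5R)-5-(2,4-dihydroxyphenyl)-4-[(R)-hydroxy(4-hydroxyphenyl)methyl]-2-(4-hydroxyphenyl)oxolan-3-yl](2,4-dihydroxyphenyl)methanone (CNP0244141.1)
Conditions: H2 (1 atm), Pd/C, THF/EtOAc, rt, stopped after uptake of six equivalents
Reagents that add atoms: none
Why: Hydrogenolysis of the six aryl benzyl ethers over Pd/C under neutral conditions should be much faster than cleavage of the ring and carbinol benzylic C–O bonds or reduction of the hydrogen-bonded aryl ketone, and it touches no stereocentre.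

Compound list
1 | 1-[4-(benzyloxy)phenyl]ethan-1-one | CC(=O)c1ccc(OCc2ccccc2)cc1 | starting material
2 | dimethyl carbonate | COC(=O)OC | starting material
3 | methyl 3-[4-(benzyloxy)phenyl]-3-oxopropanoate | COC(=O)CC(=O)c1ccc(OCc2ccccc2)cc1 | intermediate
4 | methyl bromoacetate | COC(=O)CBr | starting material
5 | dimethyl 2-[4-(benzyloxy)benzoyl]butanedioate (racemic) | COC(=O)CC(C(=O)OC)C(=O)c1ccc(OCc2ccccc2)cc1 | intermediate
6 | dimethyl (2R)-2-{(R)-[4-(benzyloxy)phenyl](hydroxy)methyl}butanedioate | COC(=O)C[C@H]([C@@H](O)c1ccc(OCc2ccccc2)cc1)C(=O)OC | intermediate (not isolated)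
7 | methyl (2R,3R)-2-[4-(benzyloxy)phenyl]-5-oxooxolane-3-carboxylate | O=C1C[C@H]([C@@H](O1)c2ccc(OCc3ccccc3)cc2)C(=O)OC | intermediate
8 | 4-(benzyloxy)benzaldehyde | O=Cc1ccc(OCc2ccccc2)cc1 | starting material
9 | methyl (2R,3R,4S)-2-[4-(benzyloxy)phenyl]-4-{(R)-[4-(benzyloxy)phenyl](hydroxy)methyl}-5-oxooxolane-3-carboxylate | O=C1[C@H]([C@@H](O)c2ccc(OCc3ccccc3)cc2)[C@H]([C@@H](O1)c4ccc(OCc5ccccc5)cc4)C(=O)OC | intermediate
10 | methyl (2R,3R,4R)-2-[4-(benzyloxy)phenyl]-4-{(R)-[4-(benzyloxy)phenyl](hydroxy)methyl}-5-oxooxolane-3-carboxylate | O=C1[C@@H]([C@@H](O)c2ccc(OCc3ccccc3)cc2)[C@H]([C@@H](O1)c4ccc(OCc5ccccc5)cc4)C(=O)OC | intermediate (not isolated)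
11 | (1R,2R,5R,6R)-2,6-bis[4-(benzyloxy)phenyl]-3,7-dioxabicyclo[3.3.0]octane-4,8-dione | O=C1[C@@H]([C@@H](O2)c3ccc(OCc4ccccc4)cc3)[C@H]([C@@H](O1)c5ccc(OCc6ccccc6)cc5)C2=O | intermediate
12 | 4-bromobenzene-1,3-diol | Oc1ccc(Br)c(O)c1 | starting material
13 | 2,4-bis(benzyloxy)-1-bromobenzene | Brc1ccc(OCc2ccccc2)cc1OCc1ccccc1 | intermediate
14 | [2,4-bis(benzyloxy)phenyl]magnesium bromide | Br[Mg]c1ccc(OCc2ccccc2)cc1OCc1ccccc1 | intermediate
15 | (1R,2R,5R,6R)-8-[2,4-bis(benzyloxy)phenyl]-2,6-bis[4-(benzyloxy)phenyl]-8-hydroxy-3,7-dioxabicyclo[3.3.0]octan-4-one (C8 anomers) | O=C1[C@@H]2[C@H]([C@@H](O1)c3ccc(OCc4ccccc4)cc3)C(O)(c3ccc(OCc4ccccc4)cc3OCc3ccccc3)O[C@H]2c2ccc(OCc3ccccc3)cc2 | intermediate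
16 | (1S,2R,5R,6R,8R)-8-[2,4-bis(benzyloxy)phenyl]-2,6-bis[4-(benzyloxy)phenyl]-3,7-dioxabicyclo[3.3.0]octan-4-one | O=C1[C@@H]2[C@H]([C@@H](O1)c3ccc(OCc4ccccc4)cc3)[C@H](c3ccc(OCc4ccccc4)cc3OCc3ccccc3)O[C@H]2c2ccc(OCc3ccccc3)cc2 | intermediate
17 | [(2R,3R,4R,5R)-5-[2,4-bis(benzyloxy)phenyl]-2-[4-(benzyloxy)phenyl]-4-{(R)-[4-(benzyloxy)phenyl](hydroxy)methyl}oxolan-3-yl][2,4-bis(benzyloxy)phenyl]methanone | O=C(c1ccc(OCc2ccccc2)cc1OCc1ccccc1)[C@@H]1[C@H]([C@@H](O)c2ccc(OCc3ccccc3)cc2)[C@H](c2ccc(OCc3ccccc3)cc2OCc2ccccc2)O[C@H]1c1ccc(OCc2ccccc2)cc1 | intermediate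
18 | [(2R,3R,4R,5R)-5-(2,4-dihydroxyphenyl)-4-[(R)-hydroxy(4-hydroxyphenyl)methyl]-2-(4-hydroxyphenyl)oxolan-3-yl](2,4-dihydroxyphenyl)methanone | O=C(c1ccc(O)cc1O)[C@@H]1[C@H]([C@@H](O)c2ccc(O)cc2)[C@H](c2ccc(O)cc2O)O[C@H]1c1ccc(O)cc1 | target

Total step count: 11. Longest linear sequence: 9 steps (steps 1–5 and 8–11); steps 6–7 are a two-step side branch to the Grignard reagent.

Steps most likely to fail

Step 3. What may go wrong: no enzyme of the panel turns over the hindered aryl ketone, or reduction outpaces racemisation so that the α-epimers are not funnelled (poor enantioface or epimer selection). The fallback sets out from aldehyde 8 and comes back at 7; it sets the same stereodiad by an auxiliary-controlled aldol addition. (4R)-4-Benzyl-1,3-oxazolidin-2-one is N-acylated with methyl 4-chloro-4-oxobutanoate (n-BuLi, THF, −78 °C) to (4R)-4-benzyl-3-(4-methoxy-4-oxobutanoyl)-1,3-oxazolidin-2-one F1. Its dibutylboron enolate (Bu2BOTf, iPr2NEt, CH2Cl2, −78 to 0 °C) should add to 8 in the Evans syn sense to give methyl (3R)-3-{(R)-[4-(benzyloxy)phenyl](hydroxy)methyl}-4-[(4R)-4-benzyl-2-oxo-1,3-oxazolidin-3-yl]-4-oxobutanoate F2. LiOH/H2O2 (THF/H2O, 0 °C) removes the auxiliary and the methyl ester, and acidification closes the γ-lactone to (2R,3R)-2-[4-(benzyloxy)phenyl]-5-oxooxolane-3-carboxylic acid F3. MeI/K2CO3 in DMF then gives 7.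

Step 5. What may go wrong: deprotonation α to the ester instead of at C3, followed by β-elimination of the lactone carboxylate, or poor facial selectivity in the protonation so that 9 is largely returned. The fallback sets out from 7 and 8 and comes back at 11; it replaces stepwise kinetic control by a thermodynamically driven aldol–lactonisation cascade in one flask. The potassium enolate of 7 (KN(SiMe3)2, THF, −78 °C) is treated with 8 and the mixture is allowed to reach about −20 °C before an AcOH quench. Potassium aldolates revert readily, so the addition becomes reversible, and only the aldolate with its oxygen cis to the C4 ester (the alkoxide of 10) can leave the equilibrium by irreversible lactonisation, the exo aryl arrangement being favoured in that closure. New compounds on its way: none F0.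

Step 8. What may go wrong: a second aryl addition to the remaining lactone before the first is complete, or sluggish addition that lets enolisation and β-elimination of a carboxylate compete. The fallback sets out from 11 and comes back at 15; it masks one lactone as its ring-opened carboxylate. LiOH (1 equiv, THF/H2O, 0 °C) should open a single lactone, the carboxylate formed shielding the neighbouring carbonyl from a second hydroxide, to give lithium (2R,3R,4R)-2-[4-(benzyloxy)phenyl]-4-{(R)-[4-(benzyloxy)phenyl](hydroxy)methyl}-5-oxooxolane-3-carboxylate F4. After drying, 14 (2.1 equiv, THF, −40 to 0 °C) is added: the first equivalent deprotonates the carbinol and is spent as 1,3-bis(benzyloxy)benzene, the second adds to the lactone, and a lithium carboxylate is inert to the arylmagnesium at this temperature. AcOH quench followed by PPTS (cat.) in CH2Cl2 relactonises the hydroxy acid to 15; any doubly opened material returns 11 on acidification.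

Further compounds
F1 | step 3 | (4R)-4-benzyl-3-(4-methoxy-4-oxobutanoyl)-1,3-oxazolidin-2-one | COC(=O)CCC(=O)N1[C@H](Cc2ccccc2)COC1=O
F2 | step 3 | methyl (3R)-3-{(R)-[4-(benzyloxy)phenyl](hydroxy)methyl}-4-[(4R)-4-benzyl-2-oxo-1,3-oxazolidin-3-yl]-4-oxobutanoate | COC(=O)C[C@H]([C@@H](O)c1ccc(OCc2ccccc2)cc1)C(=O)N1[C@H](Cc2ccccc2)COC1=O
F3 | step 3 | (2R,3R)-2-[4-(benzyloxy)phenyl]-5-oxooxolane-3-carboxylic acid | O=C1C[C@H]([C@@H](O1)c2ccc(OCc3ccccc3)cc2)C(=O)O
F0 | step 5 | none | none
F4 | step 8 | lithium (2R,3R,4R)-2-[4-(benzyloxy)phenyl]-4-{(R)-[4-(benzyloxy)phenyl](hydroxy)methyl}-5-oxooxolane-3-carboxylate | O=C1[C@@H]([C@@H](O)c2ccc(OCc3ccccc3)cc2)[C@H]([C@@H](O1)c4ccc(OCc5ccccc5)cc4)C(=O)[O-].[Li+]
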